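The synthesis rests on disconnecting the aryl ether bond O1–C8a of ring C together with the C8–side-chain bond. The key step exploits the contiguous C7(O)–C8(C)–C8a(O1) pattern of ring A: in an acyclic (1S,3S)-1,3-diaryl-1,3-diol carrying fluorine at C8a and hydrogen at C8, lithiation at C8, loss of LiF to the C8≡C8a aryne, closure of ring C by the C2 alkoxide at C8a and copper-catalysed allylation of the resulting C8 aryllithium with a Z-allylic bromide occur in one flask. The diol comes from asymmetric transfer hydrogenation of a 1,3-diketone; oxidation at C4 and acid deprotection finish the route.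

Key step: step 8

Remark: atoms are numbered as in a flavanone (O1, C2–C4, C4a, C5–C8, C8a); the side-chain olefin of the target is read as Z (CH2OH cis to the benzylic CH2) and C2 as S.

Step 1
Reactants: 1 1-(2-fluoro-4-hydroxyphenyl)ethanone
Product: 2 1-[2-fluoro-4-(methoxymethoxy)phenyl]ethanone
Conditions: MOMCl (1.2 equiv), K2CO3 (1.5 equiv), acetone, 0 °C → rt
Reagents that add atoms: chloromethyl methyl ether COCCl
Why: O-alkylation of the acidic para-acylphenoxide (Williamson-type MOM protection) should be clean, and the MOM ether later serves as the ortho-directing group at C7.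

Step 2
Reactants: 3 methyl 3,4-dihydroxybenzoate
Product: 4 methyl 3,4-bis(methoxymethoxy)benzoate
Conditions: NaH (2.4 equiv), MOMCl (2.4 equiv), DMF, 0 °C → rt
Reagents that add atoms: chloromethyl methyl ether COCCl
Why: Double Williamson-type MOM protection of the catechol bis-phenoxide gives a base-stable ring B building block.

Step 3
Reactants: 2 1-[2-fluoro-4-(methoxymethoxy)phenyl]ethanone; 4 methyl 3,4-bis(methoxymethoxy)benzoate
Product: 5 1-[3,4-bis(methoxymethoxy)phenyl]-3-[2-fluoro-4-(methoxymethoxy)phenyl]propane-1,3-dione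
Conditions: LiHMDS (2.5 equiv), THF, −78 °C → rt; aq. NH4Cl
Reagents that add atoms: none
Why: Crossed Claisen condensation of the lithium enolate of 2 with the non-enolisable ester 4 is driven by deprotonation of the 1,3-diketone, and staying at or below room temperature should keep the diketonate oxygen from displacing the ortho fluoride.

Step 4
Reactants: 5 1-[3,4-bis(methoxymethoxy)phenyl]-3-[2-fluoro-4-(methoxymethoxy)phenyl]propane-1,3-dione
Product: 6 (1S,3S)-1-[3,4-bis(methoxymethoxy)phenyl]-3-[2-fluoro-4-(methoxymethoxy)phenyl]propane-1,3-diol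
Conditions: RuCl[(S,S)-TsDPEN](p-cymene) (2 mol %), HCO2H/Et3N (5:2), DMF, 40 °C; syn diol removed by chromatography or crystallisation
Reagents that add atoms: none
Why: Noyori–Ikariya asymmetric transfer hydrogenation reduces both aryl ketones under catalyst control with the facial sense that turns aryl methyl ketones into (S)-1-arylethanols, so the anti (1S,3S)-diol is expected, its C1 carbinol being the future C2 of the flavanone.

Step 5
Reactants: 7 3-methylfuran-2(5H)-one
Product: 9 methyl (Z)-4-bromo-2-methylbut-2-enoate, via acyloxydibromoborane 8 (not isolated)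
Conditions: BBr3 (1.1 equiv), CH2Cl2, 0 °C → rt; then MeOH, 0 °C
Reagents that add atoms: boron tribromide BrB(Br)Br; methanol CO
Why: Lewis acid lactone cleavage, in which bromide opens the BBr3-activated lactone at the allylic C5–O carbon by SN2 and methanolysis gives the ester, carries the cis ring geometry of 7 directly into the Z olefin.

Step 6
Reactants: 9 methyl (Z)-4-bromo-2-methylbut-2-enoate
Product: 10 (Z)-4-bromo-2-methylbut-2-en-1-ol
Conditions: DIBAL-H (2.2 equiv), CH2Cl2, −78 °C; cold aqueous potassium sodium tartrate; used at once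
Reagents that add atoms: none
Why: 1,2-Reduction of the enoate by DIBAL-H at −78 °C should leave the allylic bromide and the olefin geometry untouched.

Step 7
Reactants: 10 (Z)-4-bromo-2-methylbut-2-en-1-ol
Product: 11 (Z)-[(4-bromo-2-methylbut-2-en-1-yl)oxy](tert-butyl)dimethylsilane
Conditions: TBSOTf (1.1 equiv), 2,6-lutidine (1.5 equiv), CH2Cl2, −78 °C
Reagents that add atoms: tert-butyldimethylsilyl trifluoromethanesulfonate CC(C)(C)[Si](C)(C)OS(=O)(=O)C(F)(F)F
Why: Silylation with a silyl triflate and a hindered, weak base should be much faster than cyclisation of the Z-bromo alcohol to 3-methyl-2,5-dihydrofuran.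

Step 8
Reactants: 6 (1S,3S)-1-[3,4-bis(methoxymethoxy)phenyl]-3-[2-fluoro-4-(methoxymethoxy)phenyl]propane-1,3-diol; 11 (Z)-[(4-bromo-2-methylbut-2-en-1-yl)oxy](tert-butyl)dimethylsilane
Product: 15 (2S,4S)-2-[3,4-bis(methoxymethoxy)phenyl]-8-[(2Z)-4-{[tert-butyl(dimethyl)silyl]oxy}-3-methylbut-2-en-1-yl]-7-(methoxymethoxy)-3,4-dihydro-2H-chromen-4-ol, via trilithiated fluoroarene 12 (not isolated), via aryne 13 (not isolated), via C8-aryllithium 14 (not isolated)
Conditions: n-BuLi (3.05 equiv), THF, −78 °C, 1 h; warm to 0 °C, 1 h; recool to −78 °C, CuBr·SMe2 (0.2 equiv), 11 (1.3 equiv), → 0 °C; H2O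
Reagents that add atoms: none
Why: Three equivalents of n-BuLi form both lithium alkoxides and then metalate C8, the only ring A position flanked by fluorine and the OMOM group (directed ortho-metalation), and on warming LiF is lost to give the C8≡C8a aryne 13. The C2 lithium alkoxide adds to C8a in an in-plane 6-exo-dig closure of ring C that forms O1–C8a; the C4 alkoxide cannot compete because it would give a four-membered ring, and attack at C8a is also the electronically preferred mode for a 3-alkoxyaryne because it leaves the carbanion at C8 next to the OMOM oxygen. The aryllithium 14, held between O1 and OMOM, is then allylated at the primary carbon of 11 under copper catalysis (SN2 rather than SN2', the γ-carbon being fully substituted), so the Z olefin is carried over unchanged. The closest known reaction type is the anionic aryne ring closure with oxygen nucleophiles (intramolecular trapping of benzynes by alcohols to chromans) combined with electrophilic capture of the aryl anion so formed. No stereocenter is created: C2 keeps its S configuration because its C–O bond is never broken, and the C4 carbinol is a spectator that step 9 oxidises. The step needs site-selective lithiation at C8 and intramolecular capture of the aryne faster than intermolecular addition of butyllithium or of 12, which the F/OMOM flanking, the exact base stoichiometry and the six-membered tether should secure.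

Step 9
Reactants: 15 (2S,4S)-2-[3,4-bis(methoxymethoxy)phenyl]-8-[(2Z)-4-{[tert-butyl(dimethyl)silyl]oxy}-3-methylbut-2-en-1-yl]-7-(methoxymethoxy)-3,4-dihydro-2H-chromen-4-ol
Product: 16 (2S)-2-[3,4-bis(methoxymethoxy)phenyl]-8-[(2Z)-4-{[tert-butyl(dimethyl)silyl]oxy}-3-methylbut-2-en-1-yl]-7-(methoxymethoxy)-2,3-dihydro-4H-chromen-4-one
Conditions: Dess–Martin periodinane (1.3 equiv), pyridine (3 equiv), CH2Cl2, 0 °C → rt
Reagents that add atoms: none
Why: Dess–Martin oxidation of the only free (secondary benzylic) alcohol under buffered, base-free conditions should give the C4 ketone without ring opening or epimerisation at C2.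

Step 10
Reactants: 16 (2S)-2-[3,4-bis(methoxymethoxy)phenyl]-8-[(2Z)-4-{[tert-butyl(dimethyl)silyl]oxy}-3-methylbut-2-en-1-yl]-7-(methoxymethoxy)-2,3-dihydro-4H-chromen-4-one
Product: 17 (2S)-2-(3,4-dihydroxyphenyl)-7-hydroxy-8-[(2Z)-4-hydroxy-3-methylbut-2-en-1-yl]-2,3-dihydro-4H-chromen-4-one
Conditions: HCl (1.25 M in MeOH), THF, 0 → 35 °C
Reagents that add atoms: none
Why: Acid-catalysed acetal exchange removes the three MOM ethers and solvolyses the primary TBS ether in one operation, and the acidic medium avoids the phenoxide-triggered retro-oxa-Michael ring opening that would racemise C2.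

Compound list
1 | 1-(2-fluoro-4-hydroxyphenyl)ethanone | CC(=O)c1ccc(O)cc1F | starting material
2 | 1-[2-fluoro-4-(methoxymethoxy)phenyl]ethanone | CC(=O)c1ccc(OCOC)cc1F | intermediate
3 | methyl 3,4-dihydroxybenzoate | COC(=O)c1ccc(O)c(O)c1 | starting material
4 | methyl 3,4-bis(methoxymethoxy)benzoate | COCOc1ccc(C(=O)OC)cc1OCOC | intermediate
5 | 1-[3,4-bis(methoxymethoxy)phenyl]-3-[2-fluoro-4-(methoxymethoxy)phenyl]propane-1,3-dione | O=C(CC(=O)c1ccc(OCOC)c(OCOC)c1)c1ccc(OCOC)cc1F | intermediate
6 | (1S,3S)-1-[3,4-bis(methoxymethoxy)phenyl]-3-[2-fluoro-4-(methoxymethoxy)phenyl]propane-1,3-diol | O[C@H](c1ccc(OCOC)c(OCOC)c1)C[C@H](O)c1ccc(OCOC)cc1F | intermediate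
7 | 3-methylfuran-2(5H)-one | CC1=CCOC1=O | starting material
8 | dibromoboryl (Z)-4-bromo-2-methylbut-2-enoate (acyloxydibromoborane, formed in the flask) | C/C(=C/CBr)C(=O)OB(Br)Br | intermediate
9 | methyl (Z)-4-bromo-2-methylbut-2-enoate | C/C(=C/CBr)C(=O)OC | intermediate
10 | (Z)-4-bromo-2-methylbut-2-en-1-ol | C/C(=C/CBr)CO | intermediate
11 | (Z)-[(4-bromo-2-methylbut-2-en-1-yl)oxy](tert-butyl)dimethylsilane | C/C(=C/CBr)CO[Si](C)(C)C(C)(C)C | intermediate
12 | trilithiated fluoroarene: dilithium dialkoxide of 6 lithiated at C8 (formed in the flask) | [Li]O[C@H](c1ccc(OCOC)c(OCOC)c1)C[C@H](O[Li])c1ccc(OCOC)c([Li])c1F | intermediate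
13 | aryne: dilithium dialkoxide with the C8≡C8a triple bond (formed in the flask) | [Li]O[C@H](c1ccc(OCOC)c(OCOC)c1)C[C@H](O[Li])C1=CC=C(OCOC)C#C1 | intermediate
14 | C8-aryllithium: lithium (2S,4S)-2-[3,4-bis(methoxymethoxy)phenyl]-8-lithio-7-(methoxymethoxy)-3,4-dihydro-2H-chromen-4-olate (formed in the flask) | [Li]c1c(OCOC)ccc2c1O[C@H](c1ccc(OCOC)c(OCOC)c1)C[C@@H]2O[Li] | intermediate
15 | (2S,4S)-2-[3,4-bis(methoxymethoxy)phenyl]-8-[(2Z)-4-{[tert-butyl(dimethyl)silyl]oxy}-3-methylbut-2-en-1-yl]-7-(methoxymethoxy)-3,4-dihydro-2H-chromen-4-ol | C/C(=C/Cc1c(OCOC)ccc2c1O[C@H](c1ccc(OCOC)c(OCOC)c1)C[C@@H]2O)CO[Si](C)(C)C(C)(C)C | intermediate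
16 | (2S)-2-[3,4-bis(methoxymethoxy)phenyl]-8-[(2Z)-4-{[tert-butyl(dimethyl)silyl]oxy}-3-methylbut-2-en-1-yl]-7-(methoxymethoxy)-2,3-dihydro-4H-chromen-4-one | C/C(=C/Cc1c(OCOC)ccc2c1O[C@H](c1ccc(OCOC)c(OCOC)c1)CC2=O)CO[Si](C)(C)C(C)(C)C | intermediate
17 | (2S)-2-(3,4-dihydroxyphenyl)-7-hydroxy-8-[(2Z)-4-hydroxy-3-methylbut-2-en-1-yl]-2,3-dihydro-4H-chromen-4-one | C/C(=C/Cc1c(O)ccc2c1O[C@H](c1ccc(O)c(O)c1)CC2=O)CO | target

Total step count: 10. Longest linear sequence: 6 steps (steps 1, 3, 4, 8, 9, 10).

Steps most likely to fail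

Step 8. What may go wrong: intermolecular capture of the aryne by butyllithium or by still-unreacted 12, reduction of the aryne by internal hydride transfer from the C2 carbinol C–H, and incomplete allylation of the hindered, doubly chelated aryllithium. The fallback separates the two bond formations and no longer uses the aryne as the platform for the C–C bond. It sets out from 6: heating its dipotassium alkoxide (KOt-Bu, DMF, 80 °C) should close ring C by intramolecular displacement of the C8a fluoride and give the 8-unsubstituted (2S,4S)-2-[3,4-bis(methoxymethoxy)phenyl]-7-(methoxymethoxy)-3,4-dihydro-2H-chromen-4-ol F1. A separate directed ortho-metalation of F1 at C8, now flanked by O1 and the OMOM oxygen (n-BuLi, 2.2 equiv, THF, −20 °C), followed by CuBr·SMe2 and 11, comes back to the route at 15.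

Step 5. What may go wrong: conjugate addition of bromide to the butenolide instead of cleavage of the C5–O bond, and re-closure of the lactone during methanolysis. The fallback builds the same ester by a Z-selective olefination without any lactone. It cannot set out from a route compound, because the failing step consumes starting material 7; it starts instead from commercial (tert-butyldimethylsilyloxy)acetaldehyde. Still–Gennari olefination of this aldehyde with methyl 2-[bis(2,2,2-trifluoroethoxy)phosphoryl]propanoate (KHMDS, 18-crown-6, THF, −78 °C) should give methyl (Z)-4-[(tert-butyldimethylsilyl)oxy]-2-methylbut-2-enoate F2. Ph3PBr2 (CH2Cl2, 0 °C) then turns the allylic silyl ether directly into the bromide, never freeing the lactonisation-prone hydroxy ester, and comes back at 9.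

Step 10. What may go wrong: acid-induced ionisation of the allylic alcohol (exchange with methanol or chloride), cyclisation of the side chain onto the C7 hydroxyl, and erosion of the C2 configuration by reversible ring opening. The fallback replaces protic solvolysis by aprotic, thiol-assisted Lewis acid cleavage followed by fluoride. It sets out from 16: ZnBr2/n-PrSH (CH2Cl2, 0 °C) should remove the three MOM groups and give (2S)-8-[(2Z)-4-{[tert-butyl(dimethyl)silyl]oxy}-3-methylbut-2-en-1-yl]-2-(3,4-dihydroxyphenyl)-7-hydroxy-2,3-dihydro-4H-chromen-4-one F3. Et3N·3HF (MeCN, rt) then removes the silyl group and arrives at 17.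

Further compounds
F1 | step 8 | (2S,4S)-2-[3,4-bis(methoxymethoxy)phenyl]-7-(methoxymethoxy)-3,4-dihydro-2H-chromen-4-ol | COCOc1ccc2c(c1)O[C@H](c1ccc(OCOC)c(OCOC)c1)C[C@@H]2O
F2 | step 5 | methyl (Z)-4-[(tert-butyldimethylsilyl)oxy]-2-methylbut-2-enoate | C/C(=C/CO[Si](C)(C)C(C)(C)C)C(=O)OC
F3 | step 10 | (2S)-8-[(2Z)-4-{[tert-butyl(dimethyl)silyl]oxy}-3-methylbut-2-en-1-yl]-2-(3,4-dihydroxyphenyl)-7-hydroxy-2,3-dihydro-4H-chromen-4-one | C/C(=C/Cc1c(O)ccc2c1O[C@H](c1ccc(O)c(O)c1)CC2=O)CO[Si](C)(C)C(C)(C)C
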